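(The numbers in the tables stem from a simulated flask for an exercise; noise was put on by code.)

Vera, who runs this resolution, and Tom, who supplies the racemization catalyst, disagree about Sunday's flask.

| setting | Sunday's | Thursday's | flask |
|---|---|---|---|
| left-handed substrate | 0.20 M | 0.20 M | 0.20 M |
| right-handed substrate | 0.20 M | 0.20 M | 0.20 M |
| partner | 0.60 M | 0.60 M | 0.600 M |
| free catalyst | 1.2 mM | 1.2 mM | 1.2 mM |
| precatalyst | 2.4 mM | 4.8 mM | 2.4 mM |
| remark | the very flask that is asked about, followed so far | run made earlier |  |
| time |  |  | 20 min |

| run | time / min | left-handed product / % | right-handed product / % | left-handed substrate / % |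
|---|---|---|---|---|
| Sunday's | 0.417 | 12.7 | 0 | 37.5 |
| Sunday's | 1.33 | 28.1 | 0.7 | 21.2 |
| Sunday's | 2.50 | 38.5 | 0.4 | 12.4 |
| Sunday's | 3.00 | 40.9 | 0.7 | 8.8 |
| Sunday's | 5.00 | 46.4 | 1.5 | 3.6 |
| Sunday's | 6.00 | 47.8 | 2.2 | 2.4 |
| Sunday's | 8.00 | 50.7 | 1.8 | 0.8 |
| Thursday's | 0.417 | 12.3 | 0 | 37.1 |
| Thursday's | 1.33 | 28.7 | 0.7 | 22.1 |
| Thursday's | 2.50 | 38.2 | 1.3 | 12.2 |
| Thursday's | 3.00 | 40.6 | 1.1 | 9.0 |
| Thursday's | 5.00 | 46.4 | 0.9 | 3.6 |
| Thursday's | 6.00 | 47.9 | 1.7 | 2.6 |
| Thursday's | 8.00 | 49.5 | 2.1 | 1.4 |

(each reading ± 0.5 percentage points)

- free catalyst is single-handed; left-handed substrate and right-handed substrate are mirror images of each other, charged as a racemate, each of them at the stated concentration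
- the numbers in the tables scatter with a standard deviation of 0.5 percentage points
- steps that have been proposed: partner + free catalyst + left-handed substrate -> free catalyst + left-handed product; partner + free catalyst + right-handed substrate -> free catalyst + right-handed product; left-handed substrate + racemization catalyst <-> right-handed substrate + racemization catalyst; racemization catalyst -> spent catalyst A; partner + racemization catalyst -> spent catalyst B; partner + precatalyst -> racemization catalyst + spent reagent
- an excess is the difference of the two amounts in percent of their sum
- an excess is below zero if the other one leads

* left-handed product and right-handed product together, in percent of the left-handed substrate and right-handed substrate charged together, at 20 min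
* excess of left-handed product over right-handed product in the product at 20 min
* whether the exchange between left-handed substrate and right-handed substrate keeps pace with the reaction: how far the product's excess at 20 min gets from its value without exchange to its value with instant exchange (above 80% keeps pace, below 20% hardly takes part, else lags behind)

Tom holds that the exchange keeps pace with the reaction, so that by 20 min left-handed product will have climbed far past the left-handed charge, 0.500 of the total. Left-handed substrate falls in Sunday's run with a mean pseudo-first-order time constant of 1.97 min, he says, so whatever crosses is consumed quickly. Left-handed substrate and product together already read 51.5% of the charge at 8.00 min.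

Vera holds that this is a plain resolution with a small leak. Thursday's run, with twice the precatalyst, reads 50.9% at that time, and each reading scatters by 0.5 percentage points. She replaces the leak by its mean. Sunday's sum, scatter included, reads as a mean crossing rate of 0.00188 min⁻¹ of the charge. Her measure is the crossing time, the right-handed half of the charge divided by that mean rate: 267 min. This is far longer than the consumption time constant, so by 20 min she expects a gain of 3.75% of the charge, 7.49% of the right-handed half. Tom objects that the rate may grow while precatalyst keeps reacting, and Vera's mean can't show that.

The forecast, which shares Vera's view but not her mean rate, gives 57.5%, an excess of 84.5%, and "hardly takes part": “roughly a tenth of the way, so exchange hardly takes part”.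

The flask gives 57.0% with an excess of 86.1%, and the exchange hardly takes part, at 9.5% of the way. Left-handed substrate and product together stand 1.07% of the charge above the left-handed charge at 10.0 min and 3.74% at 20.0 min, beside Vera's 3.75%: the crossing in this flask is not steady, as Tom warned. His view fits the long run: at 200 min, beside the crossing time of 267 min, left-handed product stands at 86.6%, past the left-handed charge.

    partner + free catalyst + left-handed substrate → free catalyst + left-handed product (k = 960 L² mol⁻² min⁻¹)
    partner + free catalyst + right-handed substrate → free catalyst + right-handed product (k = 8.70 L² mol⁻² min⁻¹)
    left-handed substrate + racemization catalyst ⇌ right-handed substrate + racemization catalyst, rate k3*[racemization catalyst]*[left-handed substrate] forward; the back reaction follows from the equilibrium constant (k = 28.0 L mol⁻¹ min⁻¹)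
    racemization catalyst → spent catalyst A (k = 1.70 × 10⁻⁵ min⁻¹)
    partner + racemization catalyst → spent catalyst B (k = 0.0300 L mol⁻¹ min⁻¹)
    partner + precatalyst → racemization catalyst + spent reagent (k = 0.0170 L mol⁻¹ min⁻¹)

In the neighbour flask with 0.0096 M of precatalyst, racemization catalyst stands at 11.1% of that charge against 11.4% in the asked flask, so Vera's crossing time scales to 66.7 min and her gain to 15.0%. The computed gain is 12.8%, with 64.2% product at an excess of 88.8%.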